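**Strategy.** Everything rests on cutting the para-quinone ring C (C8, C9, C11–C14) at C11–C12 and C13–C14. Its C12(OMe)=C13(iPr) edge is an oxygen-polarised alkyne, and C14 is the carbene carbon of a chromium alkenylcarbene fixed on C8 of the oxa-bridged ring B. One Dötz benzannulation joins ynol ether, carbene and CO (which becomes C11) into the fully substituted arene, the polarisation of the alkyne setting OMe against iPr; aqueous acid and (NH4)2Ce(NO3)6 then give the quinone hemiketal. The precursor is a tricyclic bridged methyl ketal carrying Cr(CO)5=C(OMe) on C8, whose C5 and C10 centres are relayed from one CBS reduction through Claisen rearrangement and cis-lactonisation.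

Key step: step 14

Remark: all intermediates carry the icetexane numbering of the target (ring A: C1–C5, C10; ring B: C5, C6, C7, C8, C9, C20, C10; ring C: C8, C9, C11–C14). Hemiketals 8–10 and 21 are drawn closed and are assumed to equilibrate with their open hydroxy ketone forms.

**Step 1**
Reactants: 1 4,4-dimethylcyclohex-2-en-1-one
Product: 2 2-iodo-4,4-dimethylcyclohex-2-en-1-one
Conditions: I2, pyridine, CH2Cl2, 0 °C → rt
Reagents that add atoms: iodine, II
Why: Johnson α-iodination of an enone (pyridine conjugate addition, iodination of the enolate, elimination) should place iodine on the α-carbon only.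

**Step 2**
Reactants: 2 2-iodo-4,4-dimethylcyclohex-2-en-1-one
Product: 3 2-allyl-4,4-dimethylcyclohex-2-en-1-one
Conditions: allylSnBu3, Pd(PPh3)4 (5 mol%), CuI (10 mol%), DMF, 60 °C
Reagents that add atoms: allyltributylstannane, C=CC[Sn](CCCC)(CCCC)CCCC
Why: Stille coupling of an α-iodoenone with an allylstannane installs the future C20–C9 unit on the carbon that becomes C10.

**Step 3**
Reactants: 3 2-allyl-4,4-dimethylcyclohex-2-en-1-one
Product: 4 (1R)-2-allyl-4,4-dimethylcyclohex-2-en-1-ol
Conditions: (S)-2-methyl-CBS-oxazaborolidine (15 mol%), catecholborane, toluene, −78 °C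
Reagents that add atoms: none
Why: CBS reduction, in which the α-substituted alkenyl arm is the large group so that the (S)-catalyst should give the (R)-carbinol, while catecholborane at −78 °C leaves the terminal alkene alone.

**Step 4**
Reactants: 4 (1R)-2-allyl-4,4-dimethylcyclohex-2-en-1-ol
Product: 5 ethyl 2-[(1S)-2-allyl-6,6-dimethylcyclohex-2-en-1-yl]acetate
Conditions: MeC(OEt)3, EtCO2H (cat.), 140 °C, EtOH distilled off
Reagents that add atoms: triethyl orthoacetate, CC(OCC)(OCC)OCC
Why: Johnson–Claisen rearrangement, whose suprafacial [3,3] shift transfers the carbinol configuration to the new C5–C6 bond (C5 becomes S) and moves the alkene to C10=C1.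

**Step 5**
Reactants: 5 ethyl 2-[(1S)-2-allyl-6,6-dimethylcyclohex-2-en-1-yl]acetate
Product: 7 (3aS,7aS)-7a-allyl-4,4-dimethylhexahydro-1-benzofuran-2(3H)-one, via carboxylic acid 6 (not isolated)
Conditions: LiOH, THF/MeOH/H2O, 50 °C; evaporate; then CF3CO2H/CH2Cl2 (1:4), 0 °C → rt
Reagents that add atoms: lithium hydroxide, [Li+].[OH-]
Why: Saponification followed by Markovnikov protolactonisation of the trisubstituted C10=C1 alkene (tertiary cation at C10; the monosubstituted allyl alkene is far less basic), in which the carboxyl on the C5 arm can only close the cis-fused γ-lactone under reversible conditions, so that C10 becomes S with oxygen cis to C6 and allyl trans.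

**Step 6**
Reactants: 7 (3aS,7aS)-7a-allyl-4,4-dimethylhexahydro-1-benzofuran-2(3H)-one
Product: 8 (3aS,7aS)-7a-allyl-4,4-dimethyl-2-vinyloctahydro-1-benzofuran-2-ol (both C7 epimers)
Conditions: CH2=CHMgBr (1.1 equiv), THF, −78 °C; sat. NH4Cl at −78 °C
Reagents that add atoms: vinylmagnesium bromide, C=C[Mg]Br
Why: Mono-addition of a Grignard reagent to a γ-lactone, whose tetrahedral magnesium alkoxide should persist at −78 °C and give the lactol (C7 and C8 now in place) instead of the diol.

**Step 7**
Reactants: 8 (3aS,7aS)-7a-allyl-4,4-dimethyl-2-vinyloctahydro-1-benzofuran-2-ol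
Product: 9 (5S,7S,10S)-bridged hemiketal alkene (7-hydroxy-7,10-epoxy tricycle with C8=C9)
Conditions: second-generation Grubbs catalyst (5 mol%), CH2Cl2, 40 °C
Reagents that add atoms: none
Why: Ring-closing metathesis of the C7 vinyl and C10 allyl groups closes the seven-membered ring B as its C8=C9 cis-alkene; the C7 epimers interconvert through the open hydroxy enone, and the one-atom oxygen bridge from C10 allows only the 7S hemiketal.

**Step 8**
Reactants: 9 (5S,7S,10S)-bridged hemiketal alkene
Product: 10 (5S,7S,10S)-8-iodo bridged hemiketal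
Conditions: I2, pyridine, CH2Cl2, rt
Reagents that add atoms: iodine, II
Why: Johnson α-iodination acting on the ring-opened 10-hydroxycyclohept-8-en-7-one tautomer (pyridine adds at C9, the enolate is iodinated at C8, elimination), after which the hemiketal recloses.

**Step 9**
Reactants: 10 (5S,7S,10S)-8-iodo bridged hemiketal
Product: 11 (5S,7S,10S)-8-iodo-7-methoxy bridged ketal
Conditions: MeOH, camphorsulfonic acid (10 mol%), 3 Å molecular sieves, rt
Reagents that add atoms: methanol, CO
Why: Acid-catalysed ketalisation through the open enone, in which the acyclic C7 oxocarbenium is trapped by the C10 hydroxyl to give the 8-oxabicyclo[3.2.1]octene methyl ketal as thermodynamic product, masking both the ketone and the tertiary alcohol.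

**Step 10**
Reactants: 11 (5S,7S,10S)-8-iodo-7-methoxy bridged ketal
Product: 14 pentacarbonyl[methoxy(C8-alkenyl)carbene]chromium, via vinyllithium 12 (not isolated), via lithium acylchromate 13 (not isolated)
Conditions: t-BuLi (2.1 equiv), Et2O, −78 °C; Cr(CO)6, Et2O/THF, −78 °C → rt; MeOTf, CH2Cl2, 0 °C
Reagents that add atoms: chromium hexacarbonyl, O=C=[Cr](=C=O)(=C=O)(=C=O)(=C=O)=C=O; methyl trifluoromethanesulfonate, COS(=O)(=O)C(F)(F)F
Why: Fischer carbene synthesis: iodine–lithium exchange gives the C8 vinyllithium (β-alkoxide loss would need a bridgehead alkene or a cyclic allene and should not occur), which adds to a CO ligand, and O-methylation of the acylchromate installs C14 as the carbene carbon.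

**Step 11**
Reactants: 15 N,2-dimethoxy-N-methylacetamide
Product: 16 1-methoxy-3-methylbutan-2-one
Conditions: i-PrMgCl, THF, 0 °C; aq. HCl
Reagents that add atoms: isopropylmagnesium chloride, CC(C)[Mg]Cl
Why: Weinreb ketone synthesis, whose chelated tetrahedral intermediate stops the addition at the ketone.

**Step 12**
Reactants: 16 1-methoxy-3-methylbutan-2-one
Product: 17 (Z)-1-methoxy-3-methylbut-1-en-2-yl trifluoromethanesulfonate
Conditions: LiN(SiMe3)2, THF, −78 °C; PhNTf2, −78 °C → rt
Reagents that add atoms: N-phenylbis(trifluoromethanesulfonimide), O=S(=O)(N(c1ccccc1)S(=O)(=O)C(F)(F)F)C(F)(F)F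
Why: Kinetic deprotonation at the less hindered, methoxy-bearing CH2 gives the lithium-chelated (Z)-enolate, which is O-triflated (enol triflate formation).

**Step 13**
Reactants: 17 (Z)-1-methoxy-3-methylbut-1-en-2-yl trifluoromethanesulfonate
Product: 18 1-methoxy-3-methylbut-1-yne
Conditions: KOt-Bu, THF, −78 °C → 0 °C; distilled and kept as a solution
Reagents that add atoms: none
Why: Anti E2 elimination of triflic acid from the (Z)-enol triflate (H and OTf trans) should give the ynol ether.

**Step 14**
Reactants: 14 pentacarbonyl[methoxy(C8-alkenyl)carbene]chromium; 18 1-methoxy-3-methylbut-1-yne (1.5 equiv)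
Product: 20 (5S,7S,10S)-11-hydroxy-7,12,14-trimethoxy-13-isopropyl arene bridged ketal, via arene chromium tricarbonyl complex 19 (not isolated)
Conditions: THF, 55 °C, argon; then air, Et2O, daylight, rt
Reagents that add atoms: none
Why: Dötz benzannulation: the ynol ether inserts into the Cr=C14 bond with its nucleophilic carbon C13 (β to oxygen) bonding to the electrophilic carbene carbon, which gives a methoxy-stabilised dienylcarbene at C12; CO insertion there makes the C11 ketene (bond C11–C12), and 6π electrocyclisation onto C9 followed by tautomerisation gives the phenol. The closest known reaction types are the chromium alkenylcarbene–alkyne benzannulation and the thermal benzannulation of chromium dienyl(alkoxy)carbenes to ortho-alkoxyphenols. Ring C is the only ring closed, by 6π electrocyclisation of the dienylketene (C11–C9) after the two intermolecular bonds C13–C14 and C11–C12 have formed. No stereocentre is created, and C5, C7 and C10 are spectators locked in the bridged ketal. The step needs one orientation of the alkyne (iPr carbon to C14, methoxy carbon to the CO-derived C11); the oxygen polarisation of 18 secures it electronically, and the other partner is fixed because the carbene carbon sits on C8 and only C9 carries the hydrogen needed for aromatisation. Air then removes Cr(CO)3 from the arene.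

**Step 15**
Reactants: 20 (5S,7S,10S)-11-hydroxy-7,12,14-trimethoxy-13-isopropyl arene bridged ketal
Product: 22 komaroviquinone, via hemiketal phenol 21 (not isolated)
Conditions: 1 M HCl, THF, rt; then (NH4)2Ce(NO3)6, MeCN/H2O, 0 °C
Reagents that add atoms: water, O
Why: Aqueous acid opens the bridged ketal through the acyclic, aryl-stabilised oxocarbenium to the hemiketal, and tetravalent cerium then oxidises the para-methoxyphenol to the para-quinone with loss of the C14 methyl as methanol (oxidative demethylation); the C12 methoxy is retained, and the hemiketal recloses with C7 fixed as S by the C10 bridge.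

**Compound list**
1 | 4,4-dimethylcyclohex-2-en-1-one | CC1(C)CCC(=O)C=C1 | starting material
2 | 2-iodo-4,4-dimethylcyclohex-2-en-1-one | CC1(C)CCC(=O)C(I)=C1 | intermediate
3 | 2-allyl-4,4-dimethylcyclohex-2-en-1-one | CC1(C)CCC(=O)C(CC=C)=C1 | intermediate
4 | (1R)-2-allyl-4,4-dimethylcyclohex-2-en-1-ol | O[C@H]1C(CC=C)=CC(C)(C)CC1 | intermediate
5 | ethyl 2-[(1S)-2-allyl-6,6-dimethylcyclohex-2-en-1-yl]acetate | CCOC(=O)C[C@@H]1C(CC=C)=CCCC1(C)C | intermediate
6 | 2-[(1S)-2-allyl-6,6-dimethylcyclohex-2-en-1-yl]acetic acid | OC(=O)C[C@@H]1C(CC=C)=CCCC1(C)C | intermediate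
7 | (3aS,7aS)-7a-allyl-4,4-dimethylhexahydro-1-benzofuran-2(3H)-one (cis-fused lactone; 5S,10S) | C=CC[C@@]12CCCC(C)(C)[C@@H]1CC(=O)O2 | intermediate
8 | (3aS,7aS)-7a-allyl-4,4-dimethyl-2-vinyloctahydro-1-benzofuran-2-ol (lactol, both C7 epimers) | C=CC[C@@]12CCCC(C)(C)[C@@H]1CC(O)(C=C)O2 | intermediate
9 | (5S,7S,10S)-bridged hemiketal alkene: ring A (4,4-dimethyl) fused at C5–C10 to cycloheptene ring B (C8=C9), oxygen bridge C10–O–C7, OH on C7 | C1=CC[C@@]23CCCC(C)(C)[C@@H]2C[C@]1(O)O3 | intermediate
10 | (5S,7S,10S)-8-iodo bridged hemiketal (as 9, iodine on C8) | IC1=CC[C@@]23CCCC(C)(C)[C@@H]2C[C@]1(O)O3 | intermediate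
11 | (5S,7S,10S)-8-iodo-7-methoxy bridged ketal | IC1=CC[C@@]23CCCC(C)(C)[C@@H]2C[C@]1(OC)O3 | intermediate
12 | C8 vinyllithium of the bridged methyl ketal | [Li]C1=CC[C@@]23CCCC(C)(C)[C@@H]2C[C@]1(OC)O3 | intermediate
13 | lithium pentacarbonyl(acyl)chromate, acyl carbon C14 on C8 | [Li+].[O-]C(=[Cr](=C=O)(=C=O)(=C=O)(=C=O)=C=O)C1=CC[C@@]23CCCC(C)(C)[C@@H]2C[C@]1(OC)O3 | intermediate
14 | pentacarbonyl[methoxy(C8-alkenyl)carbene]chromium, carbene carbon C14 on C8 of the (5S,7S,10S) bridged methyl ketal | COC(=[Cr](=C=O)(=C=O)(=C=O)(=C=O)=C=O)C1=CC[C@@]23CCCC(C)(C)[C@@H]2C[C@]1(OC)O3 | intermediate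
15 | N,2-dimethoxy-N-methylacetamide | COCC(=O)N(C)OC | starting material
16 | 1-methoxy-3-methylbutan-2-one | COCC(=O)C(C)C | intermediate
17 | (Z)-1-methoxy-3-methylbut-1-en-2-yl trifluoromethanesulfonate | CO/C=C(\OS(=O)(=O)C(F)(F)F)C(C)C | intermediate
18 | 1-methoxy-3-methylbut-1-yne | COC#CC(C)C | intermediate
19 | tricarbonylchromium η6-arene complex of 20 (written as arene plus Cr(CO)3 fragment) | COc1c(C(C)C)c(OC)c2c(C[C@@]34CCCC(C)(C)[C@@H]3C[C@]2(OC)O4)c1O.[Cr](=C=O)(=C=O)=C=O | intermediate
20 | (5S,7S,10S)-11-hydroxy-7,12,14-trimethoxy-13-isopropyl arene fused at C8/C9 to the bridged methyl ketal | COc1c(C(C)C)c(OC)c2c(C[C@@]34CCCC(C)(C)[C@@H]3C[C@]2(OC)O4)c1O | intermediate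
21 | (5S,7S,10S)-7,11-dihydroxy-12,14-dimethoxy-13-isopropyl arene hemiketal | COc1c(C(C)C)c(OC)c2c(C[C@@]34CCCC(C)(C)[C@@H]3C[C@]2(O)O4)c1O | intermediate
22 | komaroviquinone, (5S,7S,10S) | COC1=C(C(C)C)C(=O)C2=C(C[C@@]34CCCC(C)(C)[C@@H]3C[C@]2(O)O4)C1=O | target

**Step count.** 15 steps in total. The longest linear sequence is 12 steps (steps 1–10, 14, 15); steps 11–13 make the alkyne.

**Steps most likely to fail**

1. Step 14. The electron-rich ynol ether may oligomerise on the carbene, the dienylcarbene may close to a five-membered ring without CO insertion, and the alkyne orientation rests on electronic control alone. Fallback, from carbene complex 14 back to 22: 3-methylbut-1-yne is lithiated (n-BuLi) and borylated with 2-isopropoxy-4,4,5,5-tetramethyl-1,3,2-dioxaborolane to give 4,4,5,5-tetramethyl-2-(3-methylbut-1-yn-1-yl)-1,3,2-dioxaborolane F1. Benzannulation of 14 with this alkynylboronate (THF, 55 °C, then air) should give the C12 aryl boronate phenol F2, since alkynylboronates are known to enter this benzannulation with boron next to the new hydroxyl. NaBO3·4H2O in THF/H2O oxidises the C–B bond to the C11,C12-catechol F3. 1 M HCl followed by (NH4)2Ce(NO3)6 gives 12-O-demethylkomaroviquinone F4, and Me3SiCHN2 in MeOH/toluene methylates the acidic quinone hydroxyl to return to 22.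

2. Step 8. The ring–chain equilibrium may lie so far on the hemiketal side that the pyridine-mediated iodination of the enone form stalls. Fallback, from lactone 7 back to 11, keeping ring B open-chain-derived and the tertiary alcohol protected: Me(MeO)NH·HCl/AlMe3 opens 7 to the hydroxy Weinreb amide F5. Et3SiOTf/2,6-lutidine gives the triethylsilyl ether F6, and CH2=CHMgBr gives the vinyl ketone F7. Ring-closing metathesis with second-generation Grubbs catalyst gives the silyloxy cycloheptenone F8, and I2/pyridine gives the α-iodoenone F9. Camphorsulfonic acid in MeOH then removes the silyl group and closes the bridged methyl ketal 11.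

3. Step 5. The tertiary cation may be diverted (migration of the allyl double bond, trifluoroacetate addition to it, hydride shifts) before the carboxyl closes. Fallback, from ester 5 back to 7, replacing cationic by halonium chemistry: 5 is saponified and acid 6 is isolated. I2/NaHCO3 in MeCN/H2O effects anti iodolactonisation on the trisubstituted alkene only and gives the cis-fused iodolactone F10 (iodine on C1, trans to the lactone oxygen). Bu3SnH with azobisisobutyronitrile in toluene at 80 °C then removes the iodine to give 7.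

**Further compounds**
F1 | step 14 | 4,4,5,5-tetramethyl-2-(3-methylbut-1-yn-1-yl)-1,3,2-dioxaborolane | CC(C)C#CB1OC(C)(C)C(C)(C)O1
F2 | step 14 | (5S,7S,10S)-11-hydroxy-7,14-dimethoxy-13-isopropyl-12-(pinacolboryl) arene bridged ketal | CC(C)c1c(OC)c2c(C[C@@]34CCCC(C)(C)[C@@H]3C[C@]2(OC)O4)c(O)c1B1OC(C)(C)C(C)(C)O1
F3 | step 14 | (5S,7S,10S)-11,12-dihydroxy-7,14-dimethoxy-13-isopropyl arene bridged ketal | CC(C)c1c(OC)c2c(C[C@@]34CCCC(C)(C)[C@@H]3C[C@]2(OC)O4)c(O)c1O
F4 | step 14 | 12-O-demethylkomaroviquinone (12-hydroxyquinone hemiketal) | OC1=C(C(C)C)C(=O)C2=C(C[C@@]34CCCC(C)(C)[C@@H]3C[C@]2(O)O4)C1=O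
F5 | step 8 | 2-[(1S,2S)-2-allyl-2-hydroxy-6,6-dimethylcyclohexyl]-N-methoxy-N-methylacetamide | C=CC[C@@]1(O)CCCC(C)(C)[C@@H]1CC(=O)N(C)OC
F6 | step 8 | triethylsilyl ether of F5 | C=CC[C@@]1(O[Si](CC)(CC)CC)CCCC(C)(C)[C@@H]1CC(=O)N(C)OC
F7 | step 8 | 1-[(1S,2S)-2-allyl-6,6-dimethyl-2-(triethylsilyloxy)cyclohexyl]but-3-en-2-one | C=CC[C@@]1(O[Si](CC)(CC)CC)CCCC(C)(C)[C@@H]1CC(=O)C=C
F8 | step 8 | (5S,10S)-10-(triethylsilyloxy) bicyclic cyclohept-8-en-7-one | O=C1C=CC[C@@]2(O[Si](CC)(CC)CC)CCCC(C)(C)[C@@H]2C1
F9 | step 8 | (5S,10S)-8-iodo-10-(triethylsilyloxy) bicyclic cyclohept-8-en-7-one | O=C1C(I)=CC[C@@]2(O[Si](CC)(CC)CC)CCCC(C)(C)[C@@H]2C1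
F10 | step 5 | cis-fused iodolactone of 6 (iodine on C1, trans to the lactone oxygen) | C=CC[C@@]12[C@@H](I)CCC(C)(C)[C@@H]1CC(=O)O2
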